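Amounts first: the flask holds 2.00 equiv of nucleophile and 1.00 equiv of free base on 0.10 M of electrophile, with 0.0500 M of protic impurity.

    electrophile + nucleophile → acid set free + product (k1 = 0.016 /M/s)
    acid set free + free base ⇌ salt of the base, settled at all times (K2 = 31000 /M)
    nucleophile ⇌ dormant form (K3 = 10, k3 = 0.0032 /s)
    electrophile + protic impurity → quenched substrate (k4 = 0.026 /M/s)
    acid set free + free base ⇌ idle adduct, settled at all times (K5 = 1900 /M)
    nucleophile + acid set free ⇌ protonated nucleophile, settled at all times (K6 = 200 /M)

electrophile 0.10 M; nucleophile 2.00 equiv; free base 1.00 equiv; protic impurity 0.0500 M; time 40 min

1. part of the electrophile that has reacted at 40 min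
2. share of free nucleophile in free nucleophile and protonated nucleophile together, at 40 min

- what is said of acid set free includes idle adduct
- run time (flask): 40 min

At the bench, this excess of nucleophile reads as pseudo-first-order. Step 1 as charged gives the electrophile a half-life of 3.6 min, the run spans 11.1 such half-lives, and hardly any electrophile should remain. That rule needs c(nucleophile) to hold still, and a ratio marks its border: the forward half-life of the nucleophile into the dormant form, 3.6 min, is about equal to that of the electrophile, so the nucleophile drains while the electrophile is being counted.

By my own reckoning, c(nucleophile) relaxes with time constant 4.73 min towards a plateau of 0.0182 M, taking the pool as undrained by step 1. The excess above the plateau sums to the excess times that time constant, and the plateau sums over the whole run. The turnover count, k1 times c(nucleophile) summed over the run, is then 1.52, which by itself puts c at 78.2%. The protic impurity, if it stayed at its charge, would add 3.12 turnovers and put c at 99.0%, but it falls as it reacts. My reckoning stops at these two figures, and the first is no floor: the pool was taken as undrained by step 1.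

The forecast, stepped by hand, gives c 90.7% and fr 99.4%, with this as a ground: “Nucleophile relaxes to its dormant form”.

The flask gives c 90.6% and fr 99.4%. That c lies above the first figure and below the second, and corresponds to 2.36 turnovers in total. For the neighbour with 0.020 M of protic impurity, the same reckoning gives again 1.52 turnovers from the nucleophile, whose charge is unchanged, and 1.25 from the impurity. Its two figures are 78.2% and 93.8%. That neighbour reaches 77.6%, slightly below the first figure, which is 1.50 turnovers in total, with product at 59.7% and quenched substrate at 17.9%.

The constants were set for the occasion; the run is a simulation.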